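## Analysis of the target

The target, 2-hydroxy-6-(13-hydroxy-2-oxotridecyl)-4-methoxybenzoic acid, is one benzene ring with four substituents: CO2H on C1, a free OH on C2, OMe on C4 and the chain CH2–C(=O)–(CH2)11–OH on C6, with hydrogen on C3 and C5. It has no stereocentre, so the problem is purely one of regiochemistry on the ring. The two ring oxygens are alike in reactivity but must end up different, one as a free phenol ortho to the carboxyl group and one as a methyl ether para to it. The molecule is fragile in three ways. The para-oxygenated salicylic acid decarboxylates with acid or heat. The ketone sits two atoms from the carboxyl carbon and can close to a lactol and dehydrate to an isocoumarin. The ArCH2C(=O) methylene is acidic. The last step therefore has to be neutral, and the ketone has to be masked, at the ketone oxidation level, while the ring is built. The plan rests on one feature: the contiguous ring atoms C3(H), C2(O), C1(carboxyl) and C6(CH2 chain) are positions 3, 4, 5 and 6 of a 4-oxy-2-pyrone-5-carboxylate with the side chain on position 6. The two ring atoms left over, C4(OMe) and C5(H), are a two-carbon unit with one oxygen, which is a ketene acetal.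

## Retrosynthetic reasoning

Target 20 is traced back to keto ester 19 by cutting the three O–benzyl bonds on the phenol, the carboxyl group and the primary alcohol. All three fall in one hydrogenolysis, so the unstable free keto acid appears only in the final, neutral step.

Ketone 19 is traced back to dioxolane 18. The ketone is masked because at the pyrone stage its neighbouring CH2 would be a vinylogous 1,3-dicarbonyl methylene, acidic enough to destroy a ketene acetal. A mask at the alcohol level is not used, since a free secondary alcohol at that position would lactonise onto the ortho ester.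

Arene 18 is cut at ring bonds C3–C4 and C5–C6, which gives pyrone 14 and ketene acetal 15. Forward, 15 adds across pyrone positions 3 and 6 to give bridged lactone 16, decarboxylation gives cyclohexadiene 17, and loss of one methoxy group aromatises it. This cut is chosen because it delivers the methoxy group para to the ester while the pyrone oxygen stays ortho to it as a benzyl ether. The two oxygens are thus told apart by where they come from.

Pyrone 14 goes back to hydroxypyrone 13 by cutting the O–benzyl bond at the pyrone 4-oxygen. The cap is needed because a free enol would protonate 15.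

Hydroxypyrone 13 is opened at the lactone C–O bond to tricarbonyl ester 12, and 12 is cut at the bond between pyrone C4 and C5 into keto ester 10 and acid chloride 11. A one-operation annulation with a diacid dichloride would make the same ring, but it releases two equivalents of strong acid beside a dioxolane that sits β to a ketone. The buffered two-step version avoids this.

Keto ester 10 is cut at its C2–C3 bond to ketal acid 7 by a decarboxylative Claisen condensation with a malonic half-ester, passing through acyl imidazole 8 and acylmalonate 9. The benzyl ester is installed here so that it leaves with the other benzyl groups at the end.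

Acid 7 comes from ethyl ester 6 by hydrolysis, and 6 from keto ester 5 by ketalisation. The ketal has to be set between the two homologations, because only then is the ketone to be masked the sole ketone present.

Keto ester 5 is cut at its C2–C3 bond to acid 2 by the same decarboxylative Claisen condensation, via 3 and 4. Acid 2 is the O-benzyl ether of the commercial hydroxy acid 1, whose carboxyl carbon becomes the side-chain ketone carbon.

## Alternatives that were turned down

Alternative 1: Here the C1–carboxyl bond and the C6–CH2 bond are cut together. Fluoride would release 3,5-dimethoxybenzyne A2 from its silyl triflate A1. The anion of dimethyl malonate A3 would add to the aryne carbon remote from the flanking methoxy group, and the aryl anion would then attack an ester carbonyl, so that a C–C bond of the malonate is inserted and the homophthalate A4 results.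
- For: the acyl-alkylation of arynes is well precedented, the 3-methoxy group controls its orientation reliably, and no ring has to be built. On certainty of the key step this route is stronger than a pyrone cycloaddition with a donor-substituted diene.
- Against: A4 carries two methyl ethers, of which only the one ortho to the ester may be cleaved, and two methyl esters. The whole C11 chain is still missing and would have to be attached by turning the aliphatic ester selectively into a ketone at an acidic benzylic position. The hindered benzoate must finally be hydrolysed under conditions that favour closure to an isocoumarin. A1 itself needs several steps.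
- Comparison: the chosen strategy has the less certain key step. In return the chain is in place before the ring exists, the two oxygens are differentiated by construction, and the end game is one neutral hydrogenolysis.

Alternative 2: Here ring bond C1–C6 is cut, leading to the linear trioxo ester A5, in which the fourth carbonyl is a dioxolane. A mild carbonate base would fold A5 by aldol addition of chain C2 to the C7 ketone, dehydration and enolisation, giving the resorcylate A6.
- For: the folding is biomimetic and runs at ambient temperature. The later methylation should be selective for the 4-hydroxyl, because the 2-hydroxyl is hydrogen-bonded to the ester. On mildness of the ring-forming step this route is stronger.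
- Against: A5 is hard to assemble and to handle. It needs polyanion acylations and is prone to lactonise to a 4-hydroxy-2-pyrone or to close in Claisen fashion to an acylphloroglucinol. Its dioxolane lies β to an enolisable ketone. Methylation and desilylation add steps.
- Comparison: step counts are similar. The chosen route replaces the labile open-chain polyketone by a stable, purifiable pyrone and brings the methyl ether in with the dienophile.

Alternative 3: Here ring bonds C1–C2 and C5–C6 are cut. On heating, the silyloxydiene A7 would add to the ynoate A8, with the nucleophilic diene terminus bonding to the β-carbon of the ynoate. Loss of a methoxy group and desilylation would give the phenol A9.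
- For: the orientation of such dienes with acetylenic esters is well established, and the methyl ether and the free ortho phenol arise directly. On regiochemical precedent this route is at least as strong as the chosen one.
- Against: A8 is an internal ynoate with an alkyl group on the β-carbon, a sluggish dienophile. The temperatures needed are ones at which A7 decomposes or transfers its silyl group. The propargylic CH2 of A8 next to the ketal is prone to base-induced isomerisation to an allene. A8 takes about as many steps as pyrone 14, and A7 must be made fresh.
- Comparison: the chosen route uses a shelf-stable diene precursor and a commercial ketene acetal in excess, and the phenol emerges already protected.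

Key step: step 9

Remark on the chemistry: the target is taken as the open keto acid as drawn. Acids of this type can equilibrate with their cyclic lactol, and the route does not force either form.

## Route

Step 1
Reactants: 1 12-hydroxydodecanoic acid
Product: 2 12-(benzyloxy)dodecanoic acid
Conditions: NaH (2.5 equiv), BnBr (1.1 equiv), Bu4NI (cat.), THF, 0 °C → reflux; then aq. HCl
Reagents that add atoms: benzyl bromide, BrCc1ccccc1
Why: Williamson ether synthesis on the alkoxide–carboxylate dianion; in THF the alkoxide is by far the better nucleophile, so the ether forms at the alcohol oxygen and acidification returns the free acid. Any benzyl ester formed at the carboxylate would be cleaved by a short aqueous NaOH treatment before acidification.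

Step 2
Reactants: 2 12-(benzyloxy)dodecanoic acid
Product: 5 ethyl 14-(benzyloxy)-3-oxotetradecanoate, via acyl imidazole 3 (not isolated), via acylmalonic half ester 4 (not isolated)
Conditions: CDI, THF, rt; then KO2CCH2CO2Et, MgCl2, Et3N, THF/MeCN, rt → 40 °C; aq. HCl work-up
Reagents that add atoms: potassium ethyl malonate, CCOC(=O)CC(=O)[O-].[K+]
Why: Masamune-type decarboxylative Claisen homologation: acyl imidazole 3 C-acylates the magnesium enolate of the malonate half-ester, and the acylmalonate 4 loses CO2 on acidification to give the β-keto ester.

Step 3
Reactants: 5 ethyl 14-(benzyloxy)-3-oxotetradecanoate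
Product: 6 ethyl {2-[11-(benzyloxy)undecyl]-1,3-dioxolan-2-yl}acetate
Conditions: HOCH2CH2OH (5 equiv), TsOH·H2O (cat.), toluene, reflux, Dean–Stark
Reagents that add atoms: ethane-1,2-diol, OCCO
Why: Acid-catalysed ketalisation driven by azeotropic removal of water; the ketone of a β-keto ester ketalises cleanly, and the ethyl ester and benzyl ether are inert.

Step 4
Reactants: 6 ethyl {2-[11-(benzyloxy)undecyl]-1,3-dioxolan-2-yl}acetate
Product: 7 {2-[11-(benzyloxy)undecyl]-1,3-dioxolan-2-yl}acetic acid
Conditions: NaOH, EtOH/H2O, rt; then cold 1 M HCl to pH 4, immediate extraction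
Reagents that add atoms: sodium hydroxide, [Na+].[OH-]
Why: Saponification of the ethyl ester; dioxolane and benzyl ether are stable to hydroxide, and a brief cold acidification to about pH 4 frees the acid without opening the ketal.

Step 5
Reactants: 7 {2-[11-(benzyloxy)undecyl]-1,3-dioxolan-2-yl}acetic acid
Product: 10 benzyl 4-{2-[11-(benzyloxy)undecyl]-1,3-dioxolan-2-yl}-3-oxobutanoate, via acyl imidazole 8 (not isolated), via acylmalonic half ester 9 (not isolated)
Conditions: CDI, THF, rt; then BnO2CCH2CO2H, MgCl2, Et3N, THF/MeCN, rt → 40 °C; cold aq. citric acid work-up
Reagents that add atoms: 3-(benzyloxy)-3-oxopropanoic acid, OC(=O)CC(=O)OCc1ccccc1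
Why: Second Masamune-type decarboxylative Claisen homologation, now with the benzyl half-ester so that the new ester later falls by hydrogenolysis. The near-neutral medium spares the dioxolane, and the chelated acylmalonate 9 decarboxylates on the mildly acidic work-up.

Step 6
Reactants: 10 benzyl 4-{2-[11-(benzyloxy)undecyl]-1,3-dioxolan-2-yl}-3-oxobutanoate, 11 methyl 3-chloro-3-oxopropanoate
Product: 12 1-benzyl 5-methyl 2-({2-[11-(benzyloxy)undecyl]-1,3-dioxolan-2-yl}acetyl)-3-oxopentanedioate
Conditions: MgCl2 (1.1 equiv), pyridine (2.2 equiv), CH2Cl2, 0 °C; then 11 (1.1 equiv), 0 °C → rt; cold aq. citric acid work-up, used crude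
Reagents that add atoms: none
Why: Magnesium-mediated C-acylation of a β-keto ester with an acid chloride: chelation to MgCl2 makes C2–H acidic enough for pyridine and steers the acyl group to carbon. The medium stays cold and buffered, so the dioxolane never meets free HCl, which is the reason the classical one-pot annulation with malonyl dichloride is not used here.

Step 7
Reactants: 12 1-benzyl 5-methyl 2-({2-[11-(benzyloxy)undecyl]-1,3-dioxolan-2-yl}acetyl)-3-oxopentanedioate
Product: 13 benzyl 6-({2-[11-(benzyloxy)undecyl]-1,3-dioxolan-2-yl}methyl)-4-hydroxy-2-oxo-2H-pyran-5-carboxylate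
Conditions: DBU (1.5 equiv), toluene, 60 °C; then cold aq. citric acid
Reagents that add atoms: none
Why: Base-mediated lactonisation of a 1,3,5-tricarbonyl ester to a 4-hydroxy-2-pyrone: the enolate oxygen of the chain ketone attacks the methyl ester (6-exo-trig), methoxide leaves and the product settles as the stabilised hydroxypyrone anion. Only this oxygen and this ester can form a six-membered ring, so the mode of closure is fixed.

Step 8
Reactants: 13 benzyl 6-({2-[11-(benzyloxy)undecyl]-1,3-dioxolan-2-yl}methyl)-4-hydroxy-2-oxo-2H-pyran-5-carboxylate
Product: 14 benzyl 4-(benzyloxy)-6-({2-[11-(benzyloxy)undecyl]-1,3-dioxolan-2-yl}methyl)-2-oxo-2H-pyran-5-carboxylate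
Conditions: BnBr (1.2 equiv), K2CO3, DMF, rt
Reagents that add atoms: benzyl bromide, BrCc1ccccc1
Why: SN2 O-alkylation of the 4-hydroxy-2-pyrone anion, which under carbonate/DMF conditions reacts mainly at the 4-oxygen. Benzylation also removes the acidic enol proton that would destroy the ketene acetal in the next step.

Step 9
Reactants: 14 benzyl 4-(benzyloxy)-6-({2-[11-(benzyloxy)undecyl]-1,3-dioxolan-2-yl}methyl)-2-oxo-2H-pyran-5-carboxylate, 15 1,1-dimethoxyethene
Product: 18 benzyl 2-(benzyloxy)-6-({2-[11-(benzyloxy)undecyl]-1,3-dioxolan-2-yl}methyl)-4-methoxybenzoate, via bridged lactone 16 (not isolated), via cyclohexadiene ketal 17 (not isolated)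
Conditions: 15 (10 equiv), toluene, 120–140 °C, sealed base-washed tube
Reagents that add atoms: none
Why: Pyrone 14 is the electron-poor diene, its LUMO lowered by the lactone carbonyl and the position 5 ester, and ketene acetal 15 is the electron-rich two-carbon partner, so the reaction is an inverse-electron-demand (4+2) cycloaddition across pyrone positions 3 and 6. Bond formation should be asynchronous: the nucleophilic CH2 of 15 attacks position 6, which is β to the ester and vinylogously conjugated to the lactone carbonyl, and the developing oxocarbenium carbon closes onto position 3, giving bridged lactone 16. Lactone 16 loses CO2 by cycloreversion to cyclohexadiene 17, which eliminates methanol across the two carbons that came from 15 and so aromatises to 18. The closest known reaction type is the conversion of alkyl 2-pyrone-5-carboxylates, including 4,6-disubstituted ones, into 4-alkoxybenzoates with 1,1-dialkoxyethenes. The benzene ring is closed intermolecularly: both new ring bonds (target C3–C4 and C5–C6) come from the one cycloaddition, and the lactone bridge is excised afterwards. No stereocentre has to be controlled, since the two bridgeheads of 16 form as a racemate and are flattened on aromatisation. The selectivity the step needs is the orientation of 15 with its CH2 on position 6; the polarisation of the diene by the position 5 ester and the 4-benzyloxy group secures it and puts the methoxy group para to the ester. The dioxolane keeps the position 6 methylene from being a vinylogous dicarbonyl CH2, and the benzyl cap removes the enol proton, so 15 meets no acid.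

Step 10
Reactants: 18 benzyl 2-(benzyloxy)-6-({2-[11-(benzyloxy)undecyl]-1,3-dioxolan-2-yl}methyl)-4-methoxybenzoate
Product: 19 benzyl 2-(benzyloxy)-6-[13-(benzyloxy)-2-oxotridecyl]-4-methoxybenzoate
Conditions: 1 M aq. HCl, THF, rt
Reagents that add atoms: water, O
Why: Acid-catalysed hydrolysis of the dioxolane; benzyl ethers and the hindered benzyl ester are inert to dilute aqueous acid at ambient temperature. Keeping the carboxyl group esterified at this stage holds back dehydrative closure to an isocoumarin.

Step 11
Reactants: 19 benzyl 2-(benzyloxy)-6-[13-(benzyloxy)-2-oxotridecyl]-4-methoxybenzoate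
Product: 20 2-hydroxy-6-(13-hydroxy-2-oxotridecyl)-4-methoxybenzoic acid
Conditions: H2 (1 atm), Pd/C (10%), EtOAc/EtOH, rt
Reagents that add atoms: none
Why: Hydrogenolysis of the benzyl ester, the aryl benzyl ether and the alkyl benzyl ether over Pd/C; the aliphatic ketone, the arene and the methyl ether are not reduced under these conditions. The neutral medium and ambient temperature protect the product from decarboxylation and from lactol dehydration.

## Compound list

1 | 12-hydroxydodecanoic acid | OCCCCCCCCCCCC(=O)O | starting material
2 | 12-(benzyloxy)dodecanoic acid | OC(=O)CCCCCCCCCCCOCc1ccccc1 | intermediate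
3 | 1-[12-(benzyloxy)dodecanoyl]-1H-imidazole | O=C(CCCCCCCCCCCOCc1ccccc1)n1ccnc1 | intermediate
4 | 2-[12-(benzyloxy)dodecanoyl]-3-ethoxy-3-oxopropanoic acid (formed as its magnesium chelate) | CCOC(=O)C(C(=O)O)C(=O)CCCCCCCCCCCOCc1ccccc1 | intermediate
5 | ethyl 14-(benzyloxy)-3-oxotetradecanoate | CCOC(=O)CC(=O)CCCCCCCCCCCOCc1ccccc1 | intermediate
6 | ethyl {2-[11-(benzyloxy)undecyl]-1,3-dioxolan-2-yl}acetate | CCOC(=O)CC1(CCCCCCCCCCCOCc2ccccc2)OCCO1 | intermediate
7 | {2-[11-(benzyloxy)undecyl]-1,3-dioxolan-2-yl}acetic acid | OC(=O)CC1(CCCCCCCCCCCOCc2ccccc2)OCCO1 | intermediate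
8 | 1-({2-[11-(benzyloxy)undecyl]-1,3-dioxolan-2-yl}acetyl)-1H-imidazole | O=C(CC1(CCCCCCCCCCCOCc2ccccc2)OCCO1)n1ccnc1 | intermediate
9 | 3-(benzyloxy)-2-({2-[11-(benzyloxy)undecyl]-1,3-dioxolan-2-yl}acetyl)-3-oxopropanoic acid (formed as its magnesium chelate) | OC(=O)C(C(=O)OCc1ccccc1)C(=O)CC1(CCCCCCCCCCCOCc2ccccc2)OCCO1 | intermediate
10 | benzyl 4-{2-[11-(benzyloxy)undecyl]-1,3-dioxolan-2-yl}-3-oxobutanoate | O=C(CC(=O)CC1(CCCCCCCCCCCOCc2ccccc2)OCCO1)OCc1ccccc1 | intermediate
11 | methyl 3-chloro-3-oxopropanoate | COC(=O)CC(=O)Cl | starting material
12 | 1-benzyl 5-methyl 2-({2-[11-(benzyloxy)undecyl]-1,3-dioxolan-2-yl}acetyl)-3-oxopentanedioate (drawn as the triketo tautomer) | COC(=O)CC(=O)C(C(=O)OCc1ccccc1)C(=O)CC1(CCCCCCCCCCCOCc2ccccc2)OCCO1 | intermediate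
13 | benzyl 6-({2-[11-(benzyloxy)undecyl]-1,3-dioxolan-2-yl}methyl)-4-hydroxy-2-oxo-2H-pyran-5-carboxylate | O=C1C=C(O)C(C(=O)OCc2ccccc2)=C(CC2(CCCCCCCCCCCOCc3ccccc3)OCCO2)O1 | intermediate
14 | benzyl 4-(benzyloxy)-6-({2-[11-(benzyloxy)undecyl]-1,3-dioxolan-2-yl}methyl)-2-oxo-2H-pyran-5-carboxylate | O=C1C=C(OCc2ccccc2)C(C(=O)OCc2ccccc2)=C(CC2(CCCCCCCCCCCOCc3ccccc3)OCCO2)O1 | intermediate
15 | 1,1-dimethoxyethene | C=C(OC)OC | starting material
16 | benzyl 5-(benzyloxy)-1-({2-[11-(benzyloxy)undecyl]-1,3-dioxolan-2-yl}methyl)-8,8-dimethoxy-3-oxo-2-oxabicyclo[2.2.2]oct-5-ene-6-carboxylate (racemic; the two bridgeheads are fixed relative to each other by the bicycle) | O=C1OC2(CC3(CCCCCCCCCCCOCc4ccccc4)OCCO3)CC(OC)(OC)C1C(OCc5ccccc5)=C2C(=O)OCc6ccccc6 | intermediate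
17 | benzyl 6-(benzyloxy)-2-({2-[11-(benzyloxy)undecyl]-1,3-dioxolan-2-yl}methyl)-4,4-dimethoxycyclohexa-1,5-diene-1-carboxylate | COC1(OC)CC(CC2(CCCCCCCCCCCOCc3ccccc3)OCCO2)=C(C(=O)OCc4ccccc4)C(OCc5ccccc5)=C1 | intermediate
18 | benzyl 2-(benzyloxy)-6-({2-[11-(benzyloxy)undecyl]-1,3-dioxolan-2-yl}methyl)-4-methoxybenzoate | COc1cc(OCc2ccccc2)c(C(=O)OCc2ccccc2)c(CC2(CCCCCCCCCCCOCc3ccccc3)OCCO2)c1 | intermediate
19 | benzyl 2-(benzyloxy)-6-[13-(benzyloxy)-2-oxotridecyl]-4-methoxybenzoate | COc1cc(OCc2ccccc2)c(C(=O)OCc2ccccc2)c(CC(=O)CCCCCCCCCCCOCc2ccccc2)c1 | intermediate
20 | 2-hydroxy-6-(13-hydroxy-2-oxotridecyl)-4-methoxybenzoic acid | COc1cc(O)c(C(=O)O)c(CC(=O)CCCCCCCCCCCO)c1 | target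

## Step count and least certain steps

Total step count: 11. Longest linear sequence: 11 steps, from 1 to 20; 11 and 15 are bought.

Step 9 (key step). The cycloaddition may be too slow. The 4-benzyloxy group feeds electron density into the diene and position 6 is substituted, so thermal decomposition or oligomerisation of the ketene acetal, or a stepwise conjugate addition that never closes the second bond, could outrun ring formation. A reversed orientation of the dienophile is the second concern. The fallback gives up the ring construction and uses lateral metalation of a bought arene.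
- It sets out from acid 2, which is converted with CDI and N,O-dimethylhydroxylamine hydrochloride into 12-(benzyloxy)-N-methoxy-N-methyldodecanamide F1.
- Commercial 2-hydroxy-4-methoxy-6-methylbenzoic acid F2 is benzylated on both oxygens (BnBr, K2CO3, DMF) to benzyl 2-(benzyloxy)-4-methoxy-6-methylbenzoate F3.
- Deprotonation of the 6-methyl group of F3 with LiN(iPr)2 in THF at −78 °C and addition of F1 should give, after collapse of the chelated adduct on work-up, keto ester 19, where the route is rejoined.
- The low temperature is needed to keep the benzylic positions of the benzyl groups from being metalated.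

Step 6. Acylation may go to the enol oxygen instead of carbon, and the acid chloride may self-condense through its ketene under pyridine; pyridinium chloride could also begin to open the dioxolane if the mixture warms. The fallback forms the other ring bond instead, between pyrone positions 5 and 6. It sets out from acid 7, which is activated as acyl imidazole 8 and used to C-acylate the magnesium chelate (MgCl2, Et3N, MeCN) of dibenzyl 3-oxopentanedioate F4. The product, dibenzyl 2-({2-[11-(benzyloxy)undecyl]-1,3-dioxolan-2-yl}acetyl)-3-oxopentanedioate F5, is lactonised with DBU, with loss of benzyl alcohol, and rejoins the route at hydroxypyrone 13.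

Step 7. Instead of lactonising, the tricarbonyl anion may lose the malonyl unit by retro-Claisen cleavage, or may cyclise through carbon to an acylphloroglucinol if a second deprotonation occurs. The fallback uses an acylating agent whose second end closes the lactone spontaneously. It sets out from keto ester 10, which is treated with malonyl dichloride F6 in dilute CH2Cl2 under a slow nitrogen sweep, and it returns at hydroxypyrone 13 in one operation. The price is the HCl released, which the dioxolane must survive; this is why it is held in reserve.

Step 5. The methylene of acyl imidazole 8 lies between the activated carbonyl and the ketal carbon, so Et3N may trigger elimination that opens the dioxolane. Acid 7 may also lose its ketal on isolation and then decarboxylate. The fallback avoids both the free acid and the acyl imidazole. It sets out from ethyl ester 6, which is added at −78 °C to an excess of the lithium enolate of benzyl acetate F7 (LiN(iPr)2, THF). This crossed Claisen condensation should give keto ester 10 directly, where the route is rejoined.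

Step 10. Under acid the new ketone may enolise and attack the neighbouring benzyl ester, closing an isocoumarin with loss of benzyl alcohol before hydrolysis is complete. The fallback makes this closure deliberate and then reverses it.
- It sets out from ketal 18, which is heated with TsOH·H2O in wet toluene to give 8-(benzyloxy)-3-[11-(benzyloxy)undecyl]-6-methoxy-1H-isochromen-1-one F8.
- Aqueous KOH in EtOH opens the enol lactone to 2-(benzyloxy)-6-[13-(benzyloxy)-2-oxotridecyl]-4-methoxybenzoic acid F9 after careful acidification.
- Hydrogenolysis over Pd/C then removes the two remaining benzyl ethers and returns to the route at target 20.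

## Further compounds

F1 | step 9 | 12-(benzyloxy)-N-methoxy-N-methyldodecanamide | CON(C)C(=O)CCCCCCCCCCCOCc1ccccc1
F2 | step 9 | 2-hydroxy-4-methoxy-6-methylbenzoic acid | COc1cc(C)c(C(=O)O)c(O)c1
F3 | step 9 | benzyl 2-(benzyloxy)-4-methoxy-6-methylbenzoate | COc1cc(C)c(C(=O)OCc2ccccc2)c(OCc2ccccc2)c1
F4 | step 6 | dibenzyl 3-oxopentanedioate | O=C(CC(=O)OCc1ccccc1)CC(=O)OCc1ccccc1
F5 | step 6 | dibenzyl 2-({2-[11-(benzyloxy)undecyl]-1,3-dioxolan-2-yl}acetyl)-3-oxopentanedioate | O=C(CC(=O)C(C(=O)OCc1ccccc1)C(=O)CC1(CCCCCCCCCCCOCc2ccccc2)OCCO1)OCc1ccccc1
F6 | step 7 | malonyl dichloride | O=C(Cl)CC(=O)Cl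
F7 | step 5 | benzyl acetate | CC(=O)OCc1ccccc1
F8 | step 10 | 8-(benzyloxy)-3-[11-(benzyloxy)undecyl]-6-methoxy-1H-isochromen-1-one | O=C1OC(CCCCCCCCCCCOCc2ccccc2)=Cc2cc(OC)cc(OCc3ccccc3)c21
F9 | step 10 | 2-(benzyloxy)-6-[13-(benzyloxy)-2-oxotridecyl]-4-methoxybenzoic acid | COc1cc(OCc2ccccc2)c(C(=O)O)c(CC(=O)CCCCCCCCCCCOCc2ccccc2)c1
A1 | alternative 1 | 3,5-dimethoxy-2-(trimethylsilyl)phenyl trifluoromethanesulfonate | COc1cc(OC)c([Si](C)(C)C)c(OS(=O)(=O)C(F)(F)F)c1
A2 | alternative 1 | 3,5-dimethoxybenzyne | COC1=CC(OC)=CC#C1
A3 | alternative 1 | dimethyl malonate | COC(=O)CC(=O)OC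
A4 | alternative 1 | methyl 2,4-dimethoxy-6-(2-methoxy-2-oxoethyl)benzoate | COC(=O)Cc1cc(OC)cc(OC)c1C(=O)OC
A5 | alternative 2 | benzyl 8-[2-(11-{[tert-butyl(dimethyl)silyl]oxy}undecyl)-1,3-dioxolan-2-yl]-3,5,7-trioxooctanoate | O=C(CC(=O)CC(=O)CC(=O)CC1(CCCCCCCCCCCO[Si](C)(C)C(C)(C)C)OCCO1)OCc1ccccc1
A6 | alternative 2 | benzyl 6-{[2-(11-{[tert-butyl(dimethyl)silyl]oxy}undecyl)-1,3-dioxolan-2-yl]methyl}-2,4-dihydroxybenzoate | O=C(OCc1ccccc1)c1c(O)cc(O)cc1CC1(CCCCCCCCCCCO[Si](C)(C)C(C)(C)C)OCCO1
A7 | alternative 3 | 1,3-dimethoxy-1-(trimethylsilyloxy)buta-1,3-diene | C=C(OC)C=C(OC)O[Si](C)(C)C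
A8 | alternative 3 | benzyl 4-{2-[11-(benzyloxy)undecyl]-1,3-dioxolan-2-yl}but-2-ynoate | O=C(C#CCC1(CCCCCCCCCCCOCc2ccccc2)OCCO1)OCc1ccccc1
A9 | alternative 3 | benzyl 6-({2-[11-(benzyloxy)undecyl]-1,3-dioxolan-2-yl}methyl)-2-hydroxy-4-methoxybenzoate | COc1cc(O)c(C(=O)OCc2ccccc2)c(CC2(CCCCCCCCCCCOCc3ccccc3)OCCO2)c1
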